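## Retrosynthetic overview

1. Numbering used below: decalin C-1 (bears CMe2OH), C-4 (CH3), C-4a=C-5, C-6 (quaternary), C-8a (H); C-α is the benzylic CH. The aryl ring is finished last on a 2,6-dimethoxyphenyl carrier: C–H borylation/oxidation, double ortho-formylation, O-demethylation.
2. C-4a=C-5 comes from an enol triflate. Ring B (second ring) is closed by an intramolecular Michael addition (C-1 to C-8a); its side chain comes from an organocatalytic Michael addition of a ring-A 1,3-dione to crotonaldehyde plus a Wittig C2 unit.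
3. The C-6/C-α bond and both stereocentres come from a chiral-acid-catalysed SN1 α-alkylation of an α-methyl ketone with a racemic benzylic alcohol (new step).
4. Ring A (first ring) comes from a one-carbon ring expansion of a cyclopentanone: a β-oxido carbenoid 1,2-shift inserts C-6 together with its methyl group.
5. Building blocks: 1,3-dimethoxybenzene, 3-methylbutanal, 1,4-dioxaspiro[4.4]nonan-7-one, 1,1-dibromoethane, crotonaldehyde.

Assumption: 1 and 5 are bought as such; their O-methyl and dioxolane groups are protecting groups of resorcinol and of cyclopentane-1,3-dione and are removed in steps 12 and 3.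

## Route

Step 1
Reactants: 1 1,3-dimethoxybenzene; 2 3-methylbutanal
Product: 4 rac-1-(2,6-dimethoxyphenyl)-3-methylbutan-1-ol, via 2,6-dimethoxyphenyllithium 3 (not isolated)
Conditions: n-BuLi (1.05 equiv), THF, 0 °C to rt; then 2, −78 °C to rt; H2O
Reagents that add atoms: none
Why: Directed ortho-lithiation between the two methoxy groups followed by 1,2-addition of the aryllithium to the aldehyde gives the benzylic alcohol, whose stereocentre need not be controlled because it is ionised in step 3.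

Step 2
Reactants: 5 1,4-dioxaspiro[4.4]nonan-7-one; 6 1,1-dibromoethane
Product: 10 rac-8-methyl-1,4-dioxaspiro[4.5]decan-7-one, via 1,1-dibromoethyllithium 7 (not isolated), via dibromo alkoxide 8 (not isolated), via lithium enolate 9 (not isolated)
Conditions: LiN(iPr)2 (1.1 equiv) added to 5 + 6, THF, −95 °C; n-BuLi (1.2 equiv), −95 to 0 °C; H2O
Reagents that add atoms: none
Why: A β-oxido carbenoid (Nozaki–Yamamoto type) one-carbon ring expansion: 7 adds to the ketone, bromine–lithium exchange on 8 gives an α-bromo-α-lithio alkoxide whose semipinacol-like 1,2-shift of the ring methylene remote from the dioxolane (the other methylene is neopentyl-like and inductively deactivated by the two β-oxygens) expels LiBr and inserts the methyl-bearing carbon C-6 next to the carbonyl, and protonation of enolate 9 gives racemic 10, whose labile α-stereocentre is reset in step 3.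

Step 3
Reactants: 10 rac-8-methyl-1,4-dioxaspiro[4.5]decan-7-one; 4 rac-1-(2,6-dimethoxyphenyl)-3-methylbutan-1-ol
Product: 12 (4R)-4-[(1R)-1-(2,6-dimethoxyphenyl)-3-methylbutyl]-4-methylcyclohexane-1,3-dione, via ketal ketone 11 (not isolated)
Conditions: 10 (1.5 equiv), 4 (1 equiv), N-triflylphosphoramide of 3,3'-bis(2,4,6-triisopropylphenyl)-BINOL (5 mol%), 5 Å molecular sieves, toluene, 0 °C to rt; then 2 M HCl, THF, rt
Reagents that add atoms: water, O
Why: Proposed new method: the strong chiral Brønsted acid ionises racemic 4 to the 2,6-dimethoxy-stabilised benzylic cation, which stays as a contact ion pair with the chiral phosphoramidate while the same anion hydrogen-bonds the tetrasubstituted enol of racemic 10 (formed on the more substituted side), so that both stereolabile partners meet in one organised transition state that sets the quaternary C-6 and the benzylic C-α (both R in 11, the catalyst enantiomer being chosen accordingly) before acid hydrolysis of the dioxolane; the closest known reaction types are phosphoric-acid enol catalysis for α-functionalisation of α-branched cyclic ketones and chiral-acid-catalysed SN1 substitutions of electron-rich benzylic alcohols through ion-paired carbocations or ortho-quinone methides.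

Step 4
Reactants: 12 (4R)-4-[(1R)-1-(2,6-dimethoxyphenyl)-3-methylbutyl]-4-methylcyclohexane-1,3-dione; 13 (E)-but-2-enal
Product: 15 methyl (2E,5R)-5-{(3R)-3-[(1R)-1-(2,6-dimethoxyphenyl)-3-methylbutyl]-3-methyl-2,6-dioxocyclohexyl}hex-2-enoate, via Michael aldehyde 14 (not isolated)
Conditions: (S)-α,α-diphenylprolinol trimethylsilyl ether (10 mol%), CH2Cl2, 0 °C to rt; then Ph3P=CHCO2Me (1.3 equiv), rt
Reagents that add atoms: methyl (triphenylphosphoranylidene)acetate, COC(=O)C=P(c1ccccc1)(c1ccccc1)c1ccccc1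
Why: Iminium-catalysed Michael addition of the 1,3-dione (through C-4a) to crotonaldehyde, in which the bulky diarylsilyloxymethyl group of the (S)-catalyst shields one face of the (E)-iminium ion so that C-4 is formed with R configuration irrespective of the remote stereocentres, followed by an E-selective Wittig olefination of the aldehyde (present mainly as its cyclic hemiacetal) with the stabilised ylide.

Step 5
Reactants: 15 methyl (2E,5R)-5-{(3R)-3-[(1R)-1-(2,6-dimethoxyphenyl)-3-methylbutyl]-3-methyl-2,6-dioxocyclohexyl}hex-2-enoate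
Product: 16 methyl (5R)-5-{(3R)-3-[(1R)-1-(2,6-dimethoxyphenyl)-3-methylbutyl]-3-methyl-2,6-dioxocyclohexyl}hexanoate
Conditions: H2 (1 atm), Pd/C (10 wt%), EtOAc, Et3N (trace), rt
Reagents that add atoms: none
Why: Heterogeneous catalytic hydrogenation saturates only the conjugated enoate double bond (arene, dione and stereocentres untouched), the trace of base keeping any oxa-Michael-cyclised material in equilibrium with the open enoate.

Step 6
Reactants: 16 methyl (5R)-5-{(3R)-3-[(1R)-1-(2,6-dimethoxyphenyl)-3-methylbutyl]-3-methyl-2,6-dioxocyclohexyl}hexanoate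
Product: 18 methyl (5R)-5-{(5R)-5-[(1R)-1-(2,6-dimethoxyphenyl)-3-methylbutyl]-5-methyl-6-oxocyclohex-1-en-1-yl}hexanoate, via vinylogous triflate 17 (not isolated)
Conditions: (CF3SO2)2O (1.1 equiv), 2,6-lutidine, CH2Cl2, −78 °C; crude 17, Pd(OAc)2 (5 mol%), PPh3 (10 mol%), HCO2H, Et3N, DMF, 60 °C
Reagents that add atoms: none
Why: O-Triflation of the 2-alkyl-1,3-dione occurs at the enol oxygen remote from the quaternary centre for steric reasons, and Pd-catalysed formate reduction of the resulting vinylogous acyl triflate (oxidative addition to zerovalent palladium, decarboxylative hydride transfer, reductive elimination) unmasks the C-8a–H enone without touching any stereocentre.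

Step 7
Reactants: 18 methyl (5R)-5-{(5R)-5-[(1R)-1-(2,6-dimethoxyphenyl)-3-methylbutyl]-5-methyl-6-oxocyclohex-1-en-1-yl}hexanoate
Product: 20 methyl (1S,4R,6R,8aR)-6-[(1S)-1-(2,6-dimethoxyphenyl)-3-methylbutyl]-4,6-dimethyl-5-(trifluoromethanesulfonyloxy)-1,2,3,4,6,7,8,8a-octahydronaphthalene-1-carboxylate, via lithium enolate 19 (not isolated)
Conditions: LiN(SiMe3)2 (1.1 equiv), THF, −78 to −20 °C; then N-(5-chloropyridin-2-yl)bis(trifluoromethanesulfonimide) (1.2 equiv), −78 °C to rt; H2O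
Reagents that add atoms: N-(5-chloropyridin-2-yl)bis(trifluoromethanesulfonimide), O=S(=O)(N(c1ccc(Cl)cn1)S(=O)(=O)C(F)(F)F)C(F)(F)F
Why: Intramolecular Michael addition (6-endo) of the lithium ester enolate to the enone closes ring B, 1,3-allylic strain between the C-5 carbonyl and the C-4 substituents holding C-4–H in the enone plane so that the tether reaches C-8a from the face opposite to the C-4 methyl group (H-8a cis to that methyl) with the ester ending equatorial at C-1 in the chair-like transition state, and the regiodefined enolate 19 is trapped in situ as the enol triflate.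

Step 8
Reactants: 20 methyl (1S,4R,6R,8aR)-6-[(1S)-1-(2,6-dimethoxyphenyl)-3-methylbutyl]-4,6-dimethyl-5-(trifluoromethanesulfonyloxy)-1,2,3,4,6,7,8,8a-octahydronaphthalene-1-carboxylate
Product: 21 methyl (1S,4R,6S,8aR)-6-[(1S)-1-(2,6-dimethoxyphenyl)-3-methylbutyl]-4,6-dimethyl-1,2,3,4,6,7,8,8a-octahydronaphthalene-1-carboxylate
Conditions: Pd(OAc)2 (5 mol%), PPh3 (10 mol%), n-Bu3N, HCO2H, DMF, 60 °C
Reagents that add atoms: none
Why: Pd-catalysed formate reduction of the enol triflate (oxidative addition to zerovalent palladium, hydride transfer from formate) replaces the C-5 oxygen by hydrogen and thereby fixes the C-4a=C-5 double bond regiospecifically, no stereocentre being involved.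

Step 9
Reactants: 21 methyl (1S,4R,6S,8aR)-6-[(1S)-1-(2,6-dimethoxyphenyl)-3-methylbutyl]-4,6-dimethyl-1,2,3,4,6,7,8,8a-octahydronaphthalene-1-carboxylate
Product: 22 2-{(1S,4R,6S,8aR)-6-[(1S)-1-(2,6-dimethoxyphenyl)-3-methylbutyl]-4,6-dimethyl-1,2,3,4,6,7,8,8a-octahydronaphthalen-1-yl}propan-2-ol
Conditions: MeMgBr (4 equiv), THF, 0 °C to rt; aqueous NH4Cl
Reagents that add atoms: methylmagnesium bromide, C[Mg]Br
Why: Double Grignard addition of MeMgBr to the methyl ester gives the tertiary carbinol without affecting the stereocentres, C-1 already being in its equatorial and thermodynamically preferred configuration.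

Step 10
Reactants: 22 2-{(1S,4R,6S,8aR)-6-[(1S)-1-(2,6-dimethoxyphenyl)-3-methylbutyl]-4,6-dimethyl-1,2,3,4,6,7,8,8a-octahydronaphthalen-1-yl}propan-2-ol
Product: 24 2-{(1S,4R,6S,8aR)-6-[(1S)-1-(4-hydroxy-2,6-dimethoxyphenyl)-3-methylbutyl]-4,6-dimethyl-1,2,3,4,6,7,8,8a-octahydronaphthalen-1-yl}propan-2-ol, via aryl boronate 23 (not isolated)
Conditions: [Ir(OMe)(cod)]2 (1.5 mol%), 4,4'-di-tert-butyl-2,2'-bipyridine (3 mol%), B2pin2 (1.5 equiv), THF, 80 °C; then H2O2, NaOH, THF/H2O, 0 °C
Reagents that add atoms: hydrogen peroxide, OO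
Why: Sterically governed Ir-catalysed C–H borylation takes place at the only arene C–H that is not ortho to a substituent (para to the benzylic carbon), and oxidation of the aryl boronate with basic hydrogen peroxide (1,2-aryl shift from boron to oxygen) gives the phenol while the hindered trisubstituted alkene and the tertiary alcohol are inert.

Step 11
Reactants: 24 2-{(1S,4R,6S,8aR)-6-[(1S)-1-(4-hydroxy-2,6-dimethoxyphenyl)-3-methylbutyl]-4,6-dimethyl-1,2,3,4,6,7,8,8a-octahydronaphthalen-1-yl}propan-2-ol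
Product: 25 2-{(1S,4R,6S,8aR)-6-[(1S)-1-(3,5-diformyl-4-hydroxy-2,6-dimethoxyphenyl)-3-methylbutyl]-4,6-dimethyl-1,2,3,4,6,7,8,8a-octahydronaphthalen-1-yl}propan-2-ol
Conditions: MgCl2 (6 equiv), Et3N (12 equiv), paraformaldehyde (20 equiv), THF, reflux; dilute HCl work-up
Reagents that add atoms: paraformaldehyde (as formaldehyde), C=O
Why: Magnesium-phenoxide-directed ortho-formylation (Casiraghi–Skattebøl conditions) hydroxymethylates and then oxidises (formaldehyde as hydride acceptor) both positions flanking the phenol, each of which is further activated by an adjacent methoxy group, under basic conditions that spare the tertiary alcohol and the alkene.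

Step 12
Reactants: 25 2-{(1S,4R,6S,8aR)-6-[(1S)-1-(3,5-diformyl-4-hydroxy-2,6-dimethoxyphenyl)-3-methylbutyl]-4,6-dimethyl-1,2,3,4,6,7,8,8a-octahydronaphthalen-1-yl}propan-2-ol
Product: 26 2-{(1S,4R,6S,8aR)-6-[(1S)-1-(3,5-diformyl-2,4,6-trihydroxyphenyl)-3-methylbutyl]-4,6-dimethyl-1,2,3,4,6,7,8,8a-octahydronaphthalen-1-yl}propan-2-ol (CNP0200991.2)
Conditions: NaSEt (8 equiv), DMF, 110 °C; then 1 M HCl
Reagents that add atoms: none
Why: Nucleophilic (SN2) O-demethylation by ethanethiolate is facilitated because each methoxy group is ortho and para to a formyl group (stabilised aryloxide leaving group), and these basic conditions leave the tertiary alcohol, the alkene and all stereocentres untouched, giving the target after acidification.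

## Compound list

The CIP descriptors at C-α and C-6 change between 18, 20 and 21 only because ligand priorities change; the geometry is the same throughout, as the SMILES show.

1 | 1,3-dimethoxybenzene | COc1cccc(OC)c1 | starting material
2 | 3-methylbutanal | CC(C)CC=O | starting material
3 | 2,6-dimethoxyphenyllithium | [Li]c1c(OC)cccc1OC | intermediate
4 | rac-1-(2,6-dimethoxyphenyl)-3-methylbutan-1-ol | CC(C)CC(O)c1c(OC)cccc1OC | intermediate
5 | 1,4-dioxaspiro[4.4]nonan-7-one | O=C1CCC2(C1)OCCO2 | starting material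
6 | 1,1-dibromoethane | CC(Br)Br | starting material
7 | 1,1-dibromoethyllithium | [Li]C(C)(Br)Br | intermediate
8 | lithium 7-(1,1-dibromoethyl)-1,4-dioxaspiro[4.4]nonan-7-olate | CC(Br)(Br)C1([O-])CCC2(C1)OCCO2.[Li+] | intermediate
9 | lithium 8-methyl-1,4-dioxaspiro[4.5]dec-7-en-7-olate | CC1=C([O-])CC2(CC1)OCCO2.[Li+] | intermediate
10 | rac-8-methyl-1,4-dioxaspiro[4.5]decan-7-one | CC1CCC2(CC1=O)OCCO2 | intermediate
11 | (8R)-8-[(1R)-1-(2,6-dimethoxyphenyl)-3-methylbutyl]-8-methyl-1,4-dioxaspiro[4.5]decan-7-one | CC(C)C[C@H](c1c(OC)cccc1OC)[C@]1(C)C(=O)CC2(CC1)OCCO2 | intermediate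
12 | (4R)-4-[(1R)-1-(2,6-dimethoxyphenyl)-3-methylbutyl]-4-methylcyclohexane-1,3-dione | CC(C)C[C@H](c1c(OC)cccc1OC)[C@]1(C)C(=O)CC(=O)CC1 | intermediate
13 | (E)-but-2-enal (crotonaldehyde) | C/C=C/C=O | starting material
14 | (3R)-3-{(3R)-3-[(1R)-1-(2,6-dimethoxyphenyl)-3-methylbutyl]-3-methyl-2,6-dioxocyclohexyl}butanal (ring C-1 enolised, mainly as cyclic hemiacetal) | CC(C)C[C@H](c1c(OC)cccc1OC)[C@]1(C)C(=O)C([C@H](C)CC=O)C(=O)CC1 | intermediate
15 | methyl (2E,5R)-5-{(3R)-3-[(1R)-1-(2,6-dimethoxyphenyl)-3-methylbutyl]-3-methyl-2,6-dioxocyclohexyl}hex-2-enoate | CC(C)C[C@H](c1c(OC)cccc1OC)[C@]1(C)C(=O)C([C@H](C)C/C=C/C(=O)OC)C(=O)CC1 | intermediate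
16 | methyl (5R)-5-{(3R)-3-[(1R)-1-(2,6-dimethoxyphenyl)-3-methylbutyl]-3-methyl-2,6-dioxocyclohexyl}hexanoate | CC(C)C[C@H](c1c(OC)cccc1OC)[C@]1(C)C(=O)C([C@H](C)CCCC(=O)OC)C(=O)CC1 | intermediate
17 | methyl (5R)-5-{(5R)-5-[(1R)-1-(2,6-dimethoxyphenyl)-3-methylbutyl]-5-methyl-6-oxo-2-(trifluoromethanesulfonyloxy)cyclohex-1-en-1-yl}hexanoate | CC(C)C[C@H](c1c(OC)cccc1OC)[C@]1(C)C(=O)C([C@H](C)CCCC(=O)OC)=C(OS(=O)(=O)C(F)(F)F)CC1 | intermediate
18 | methyl (5R)-5-{(5R)-5-[(1R)-1-(2,6-dimethoxyphenyl)-3-methylbutyl]-5-methyl-6-oxocyclohex-1-en-1-yl}hexanoate | CC(C)C[C@H](c1c(OC)cccc1OC)[C@]1(C)C(=O)C([C@H](C)CCCC(=O)OC)=CCC1 | intermediate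
19 | lithium (1S,4R,6R,8aR)-6-[(1S)-1-(2,6-dimethoxyphenyl)-3-methylbutyl]-1-(methoxycarbonyl)-4,6-dimethyl-1,2,3,4,6,7,8,8a-octahydronaphthalen-5-olate | CC(C)C[C@H](c1c(OC)cccc1OC)[C@]1(C)C([O-])=C2[C@H](C)CC[C@H](C(=O)OC)[C@H]2CC1.[Li+] | intermediate
20 | methyl (1S,4R,6R,8aR)-6-[(1S)-1-(2,6-dimethoxyphenyl)-3-methylbutyl]-4,6-dimethyl-5-(trifluoromethanesulfonyloxy)-1,2,3,4,6,7,8,8a-octahydronaphthalene-1-carboxylate | CC(C)C[C@H](c1c(OC)cccc1OC)[C@]1(C)C(OS(=O)(=O)C(F)(F)F)=C2[C@H](C)CC[C@H](C(=O)OC)[C@H]2CC1 | intermediate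
21 | methyl (1S,4R,6S,8aR)-6-[(1S)-1-(2,6-dimethoxyphenyl)-3-methylbutyl]-4,6-dimethyl-1,2,3,4,6,7,8,8a-octahydronaphthalene-1-carboxylate | CC(C)C[C@H](c1c(OC)cccc1OC)[C@]1(C)C=C2[C@H](C)CC[C@H](C(=O)OC)[C@H]2CC1 | intermediate
22 | 2-{(1S,4R,6S,8aR)-6-[(1S)-1-(2,6-dimethoxyphenyl)-3-methylbutyl]-4,6-dimethyl-1,2,3,4,6,7,8,8a-octahydronaphthalen-1-yl}propan-2-ol | CC(C)C[C@H](c1c(OC)cccc1OC)[C@]1(C)C=C2[C@H](C)CC[C@H](C(C)(C)O)[C@H]2CC1 | intermediate
23 | 2-{(1S,4R,6S,8aR)-6-[(1S)-1-[2,6-dimethoxy-4-(4,4,5,5-tetramethyl-1,3,2-dioxaborolan-2-yl)phenyl]-3-methylbutyl]-4,6-dimethyl-1,2,3,4,6,7,8,8a-octahydronaphthalen-1-yl}propan-2-ol | CC(C)C[C@H](c1c(OC)cc(B3OC(C)(C)C(C)(C)O3)cc1OC)[C@]1(C)C=C2[C@H](C)CC[C@H](C(C)(C)O)[C@H]2CC1 | intermediate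
24 | 2-{(1S,4R,6S,8aR)-6-[(1S)-1-(4-hydroxy-2,6-dimethoxyphenyl)-3-methylbutyl]-4,6-dimethyl-1,2,3,4,6,7,8,8a-octahydronaphthalen-1-yl}propan-2-ol | CC(C)C[C@H](c1c(OC)cc(O)cc1OC)[C@]1(C)C=C2[C@H](C)CC[C@H](C(C)(C)O)[C@H]2CC1 | intermediate
25 | 2-{(1S,4R,6S,8aR)-6-[(1S)-1-(3,5-diformyl-4-hydroxy-2,6-dimethoxyphenyl)-3-methylbutyl]-4,6-dimethyl-1,2,3,4,6,7,8,8a-octahydronaphthalen-1-yl}propan-2-ol | CC(C)C[C@H](c1c(OC)c(C=O)c(O)c(C=O)c1OC)[C@]1(C)C=C2[C@H](C)CC[C@H](C(C)(C)O)[C@H]2CC1 | intermediate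
26 | 2-{(1S,4R,6S,8aR)-6-[(1S)-1-(3,5-diformyl-2,4,6-trihydroxyphenyl)-3-methylbutyl]-4,6-dimethyl-1,2,3,4,6,7,8,8a-octahydronaphthalen-1-yl}propan-2-ol (CNP0200991.2) | CC(C)C[C@H](c1c(O)c(C=O)c(O)c(C=O)c1O)[C@]1(C)C=C2[C@H](C)CC[C@H](C(C)(C)O)[C@H]2CC1 | target

## Step count and risks

Total steps: 12. Longest linear sequence: 11 steps (5 to 26, steps 2 to 12); step 1 is a one-step branch that joins at step 3.

The three steps most likely to fail:

Step 3 (the proposed new step). The benzylic cation may instead eliminate to the styrene or attack another arene, and the sense and level of induction at C-6/C-α are unproven. Fallback with known chemistry, setting out from enolate 9 (made as in step 2) and from 4, returning at 12: quench 9 with Me3SiCl to get the regiodefined silyl enol ether trimethyl[(8-methyl-1,4-dioxaspiro[4.5]dec-7-en-7-yl)oxy]silane F5, and acetylate 4 (Ac2O, pyridine) to rac-1-(2,6-dimethoxyphenyl)-3-methylbutyl acetate F6. A ZnBr2-promoted SN1 (Mukaiyama-type) alkylation of F5 with F6 in CH2Cl2 at −78 °C gives 8-[1-(2,6-dimethoxyphenyl)-3-methylbutyl]-8-methyl-1,4-dioxaspiro[4.5]decan-7-one as a mixture of stereoisomers F7. Aqueous HCl then gives the dione 4-[1-(2,6-dimethoxyphenyl)-3-methylbutyl]-4-methylcyclohexane-1,3-dione as a mixture of stereoisomers F8. Chromatographic separation of the diastereomers and preparative chiral-phase chromatography of the racemate deliver 12.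

Step 2. The 1,2-shift could involve the methylene next to the dioxolane, or the carbenoid could simply enolise the ketone. Fallback, setting out from 5 and returning at 10, in which the enol silane fixes the regiochemistry: kinetic deprotonation away from the dioxolane (LiN(iPr)2, Me3SiCl, THF, −78 °C) gives trimethyl[(1,4-dioxaspiro[4.4]non-7-en-7-yl)oxy]silane F1. Ethylidene transfer (Et2Zn, CH3CHI2) gives the siloxycyclopropane trimethyl[(6'-methylspiro[1,3-dioxolane-2,3'-bicyclo[3.1.0]hexan]-1'-yl)oxy]silane F2. FeCl3 in DMF (Saegusa–Ito oxidative opening of the internal cyclopropane bond) gives the ring-enlarged 9-chloro-8-methyl-1,4-dioxaspiro[4.5]decan-7-one F3. NaOAc in MeOH eliminates to 8-methyl-1,4-dioxaspiro[4.5]dec-8-en-7-one F4, and hydrogenation (H2, Pd/C) returns to 10.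

Step 11. The second ortho-formylation of the magnesium-chelated salicylaldehyde may stall at the mono-aldehyde. Fallback, setting out from 24 and returning at 25: base-mediated double hydroxymethylation (aqueous HCHO, NaOH, rt; Lederer–Manasse reaction) gives the bis(hydroxymethyl)phenol 2-{(1S,4R,6S,8aR)-6-[(1S)-1-[4-hydroxy-3,5-bis(hydroxymethyl)-2,6-dimethoxyphenyl]-3-methylbutyl]-4,6-dimethyl-1,2,3,4,6,7,8,8a-octahydronaphthalen-1-yl}propan-2-ol F9. Activated MnO2 in CH2Cl2 then oxidises only the two benzylic alcohols to give 25.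

Further compounds
F1 | step 2 | trimethyl[(1,4-dioxaspiro[4.4]non-7-en-7-yl)oxy]silane | C[Si](C)(C)OC1=CCC2(C1)OCCO2
F2 | step 2 | trimethyl[(6'-methylspiro[1,3-dioxolane-2,3'-bicyclo[3.1.0]hexan]-1'-yl)oxy]silane | C[Si](C)(C)OC12CC3(CC1C2C)OCCO3
F3 | step 2 | 9-chloro-8-methyl-1,4-dioxaspiro[4.5]decan-7-one | CC1C(Cl)CC2(CC1=O)OCCO2
F4 | step 2 | 8-methyl-1,4-dioxaspiro[4.5]dec-8-en-7-one | CC1=CCC2(CC1=O)OCCO2
F5 | step 3 | trimethyl[(8-methyl-1,4-dioxaspiro[4.5]dec-7-en-7-yl)oxy]silane | CC1=C(O[Si](C)(C)C)CC2(CC1)OCCO2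
F6 | step 3 | rac-1-(2,6-dimethoxyphenyl)-3-methylbutyl acetate | CC(C)CC(OC(C)=O)c1c(OC)cccc1OC
F7 | step 3 | 8-[1-(2,6-dimethoxyphenyl)-3-methylbutyl]-8-methyl-1,4-dioxaspiro[4.5]decan-7-one (mixture of stereoisomers) | CC(C)CC(c1c(OC)cccc1OC)C1(C)C(=O)CC2(CC1)OCCO2
F8 | step 3 | 4-[1-(2,6-dimethoxyphenyl)-3-methylbutyl]-4-methylcyclohexane-1,3-dione (mixture of stereoisomers) | CC(C)CC(c1c(OC)cccc1OC)C1(C)C(=O)CC(=O)CC1
F9 | step 11 | 2-{(1S,4R,6S,8aR)-6-[(1S)-1-[4-hydroxy-3,5-bis(hydroxymethyl)-2,6-dimethoxyphenyl]-3-methylbutyl]-4,6-dimethyl-1,2,3,4,6,7,8,8a-octahydronaphthalen-1-yl}propan-2-ol | CC(C)C[C@H](c1c(OC)c(CO)c(O)c(CO)c1OC)[C@]1(C)C=C2[C@H](C)CC[C@H](C(C)(C)O)[C@H]2CC1
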